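Z.G was what I wanted here, and it forms from Z and G, with G fed from E in the second phase.

    G ⇌ E, rate k1*([G] - [E]/K1) per volume of the first phase (K1 = 0.82, k1 = 0.0879 s⁻¹)
    Z + G → Z.G (k2 = 0.130 L mol⁻¹ s⁻¹)
    2 G → G2 (k3 = 0.0383 L mol⁻¹ s⁻¹)
    G + Q → G.Q (k4 = 8.60 L mol⁻¹ s⁻¹)

Z 0.43 M; E 0.473 M; Q 8.60 mM; time 30 s; volume of the second phase over the first 0.50

- where a step has two of a species, its rate is k times that concentration squared, and two are used at each turn
- in the second phase: E; everything else is in the first
- charges count per volume of the first phase; a concentration in a rate is the amount of a species over the volume of its own phase; every rate counts per litre of the first phase
- run time (flask): 30 s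

- Z.G at 30 s, in percent of the Z charged
- the change that raises the amount of Z.G at 30 s, in percent of the Z charged most ("none" if none brings more than 2 percentage points) (east / west / none)
- amount of Z.G at 30 s, in percent of the Z charged, after west

- east: doubling the transfer coefficient of step 1, all else as stated
- west: doubling the amount of E, all else as stated

**Frozen share.** The reagent sat in two places, and the crossing kept sharing it out. At balance, each unit of G had a partner of E set by the partition ratio and the volume ratio. I named this the standing share, the part of the unspent reagent present as G,: 70.9%. The gap to that balance shrank with a time constant of about 3.31 s, shorter than the run of 30 s. G started from nothing, so the share began below this value, but I froze it for the run as an approximation.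

**Two extremes.** Q reacted faster than Z per unit of each, so I took its whole charge off the reagent. That left 0.464 M, and G stood at 0.329 M. In the high version G stayed there, and Z fell by a pseudo-first-order law to give 72.3%. In the low version the reagent burned at its opening pace throughout, 0.0575 s⁻¹, which gave 45.8%. The reagent does wear, which pulled the flask below the high figure. The pace slackens as Z and G fall, which lifted it above the low one, though the late start of the crossing pulled against that.

**Doubled charges.** With E doubled, G stood at 0.665 M. The extremes became 64.1% and 92.5%. A doubled transfer coefficient left the share unchanged. I chose west.

**The result.** The forecast gave 48.5% (45% to 52%), west as best, and 69% after it (64% to 74%), holding that “Doubling E nearly doubles the G exposure”. The flask gave 48.7%, above my low figure and below my high one. West added 24 percentage points, east 1.6 points, and west ended at 72.6%, between my two estimates.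

**Share held.** At 30.0 s the flask's G and E gave a share of 67.9%, against my 70.9%. The neighbour flask read at 80 s gave 69.4%. So by then G followed the wearing reagent. The yield of the flask stayed at 48.7% through the wearing away of E together with the length of the run. With E held, the flask gave 86.2%, and left to 300 s it reached 81.8%.

(All constants stand for no real mixture; the flask was simulated.)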